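**Retrosynthetic overview**
1. The target comes from Wittig methylenation of the 8-oxo cis-decalin keto acid (C8=C17 is made last).
2. Ring B comes from a one-carbon ring expansion. C-9, already carrying the whole side chain, is inserted between C-8 and C-10 of a (Z)-alkylidene cis-hydrindane by an oxidative 1,2-shift of the quaternary C-10.
3. The side chain is built by Wittig olefination (C8=C9), cross-metathesis with methyl acrylate (C13=C14), and a catalyst-controlled conjugate methylation (C-13, C-16).
4. The cis-hydrindanone acid comes from a Michael/alkylation annulation of 2-methylcyclopentenone with 5-chloropentanenitrile, then convex-face C-4 methylation, nitrile hydrolysis and resolution.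
5. Ring order: the five-membered ring is bought, ring A is annulated onto it, and ring B is made from the five-membered ring by expansion.

Assumption: the SMILES is read literally as a 5,10-cis-fused labdane (H-5, C-20, C-11 and the C-4 methyl on one face; CO2H and H-9 on the other; 13R), labdane numbering is used for atoms, the enantiomer of the resolving amine is the one that gives the configuration drawn, and the antipode named for Tol-BINAP is the one I expect to match and would be swapped if the sign proves opposite.

**Step 1**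
Reactants: 1 5-chloropentanenitrile; 2 2-methylcyclopent-2-en-1-one
Product: 4 (±)-cis-7a-methyl-1-oxooctahydro-1H-indene-4-carbonitrile (H-3a and 7a-CH3 syn; C-4 epimer mixture), via lithium enolate 3 (not isolated)
Conditions: LiN(i-Pr)2 (1.05 equiv), THF–DMPU, −78 °C; 2, −78 → −20 °C; then NaI (0.2 equiv), 45 °C
Reagents that add atoms: none
Why: Michael-initiated ring closure, in which the lithiated nitrile ends up in THF–DMPU as the thermodynamic 1,4-adduct and the tetrasubstituted enolate 3 released at C-10 closes ring A by a 6-exo-tet alkylation that can only give the cis fusion (H-5 syn to C-20), C-4 being left as an irrelevant epimer mixture.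

**Step 2**
Reactants: 4 (±)-cis-7a-methyl-1-oxooctahydro-1H-indene-4-carbonitrile
Product: 6 (±)-(3aS*,4S*,7aR*)-4,7a-dimethyl-1-oxooctahydro-1H-indene-4-carbonitrile, via dilithio dianion 5 (not isolated)
Conditions: LiN(i-Pr)2 (2.3 equiv), THF, −78 → −20 °C; MeI (1.05 equiv), −78 °C; H2O
Reagents that add atoms: iodomethane, CI
Why: Dianion alkylation, in which the more basic and slim N-lithio ketenimine takes the single equivalent of MeI before the ketone enolate, and because the linear C=C=N unit has no allylic strain ring A keeps the chair with C-8 axial, so MeI enters equatorially from the convex face and places the new methyl syn to H-5 and C-20 and the nitrile on the concave face.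

**Step 3**
Reactants: 6 (±)-(3aS*,4S*,7aR*)-4,7a-dimethyl-1-oxooctahydro-1H-indene-4-carbonitrile
Product: 7 (±)-(3aR*,4S*,7aR*)-4,7a-dimethyl-1-oxooctahydro-1H-indene-4-carboxylic acid
Conditions: KOH, HOCH2CH2OH–H2O, 170 °C; then aq HCl
Reagents that add atoms: potassium hydroxide, [K+].[OH-]; water, O
Why: Alkaline hydrolysis of a tertiary nitrile, helped by the 1,3-diaxial ketone whose hydrate can add to the nitrile, in a molecule that has no epimerisable stereocentre.

**Step 4**
Reactants: 7 (±)-(3aR*,4S*,7aR*)-4,7a-dimethyl-1-oxooctahydro-1H-indene-4-carboxylic acid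
Product: 9 (3aR,4S,7aR)-4,7a-dimethyl-1-oxooctahydro-1H-indene-4-carboxylic acid (single enantiomer), via phenylethylammonium salt 8 (not isolated)
Conditions: PhCH(CH3)NH2 (0.55 equiv, antipode that crystallises with the 3aR,4S,7aR acid), EtOAc–EtOH, two crystallisations; wet cake into 1 M HCl/EtOAc
Reagents that add atoms: none
Why: Classical resolution by fractional crystallisation of diastereomeric ammonium carboxylates fixes the absolute configuration of C-4, C-5 and C-10 in one operation.

**Step 5**
Reactants: 10 5-bromopent-1-ene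
Product: 11 (pent-4-en-1-yl)triphenylphosphonium bromide
Conditions: PPh3, MeCN, reflux
Reagents that add atoms: triphenylphosphine, c1ccc(cc1)P(c1ccccc1)c1ccccc1
Why: Simple SN2 quaternisation of a primary bromide; no stereocentre is involved.

**Step 6**
Reactants: 9 (3aR,4S,7aR)-4,7a-dimethyl-1-oxooctahydro-1H-indene-4-carboxylic acid; 11 (pent-4-en-1-yl)triphenylphosphonium bromide
Product: 13 (1Z,3aR,4S,7aR)-4,7a-dimethyl-1-(pent-4-en-1-ylidene)octahydro-1H-indene-4-carboxylic acid, via ylide 12 (not isolated)
Conditions: 11 (2.5 equiv), KOt-Bu (3.4 equiv), THF, 0 °C → reflux; aq HCl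
Reagents that add atoms: none
Why: Wittig olefination of a cyclopentanone next to a methyl-bearing quaternary carbon, the situation of steroidal 17-ketones, where unstabilised ylides give under kinetic control the (Z)-alkylidene with the chain syn to the quaternary carbon, the acid travelling as its carboxylate.

**Step 7**
Reactants: 13 (1Z,3aR,4S,7aR)-4,7a-dimethyl-1-(pent-4-en-1-ylidene)octahydro-1H-indene-4-carboxylic acid; 14 methyl acrylate
Product: 15 (1Z,3aR,4S,7aR)-1-[(4E)-6-methoxy-6-oxohex-4-en-1-ylidene]-4,7a-dimethyloctahydro-1H-indene-4-carboxylic acid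
Conditions: second-generation Hoveyda–Grubbs catalyst (5 mol %), 14 (5 equiv), CH2Cl2, 40 °C
Reagents that add atoms: none
Why: Olefin cross-metathesis of a reactive terminal alkene with an acrylate gives the E-enoate, while the hindered trisubstituted C8=C9 alkene and the free acid are spectators.

**Step 8**
Reactants: 15 (1Z,3aR,4S,7aR)-1-[(4E)-6-methoxy-6-oxohex-4-en-1-ylidene]-4,7a-dimethyloctahydro-1H-indene-4-carboxylic acid
Product: 16 (1Z,3aR,4S,7aR)-1-[(4R)-6-methoxy-4-methyl-6-oxohexylidene]-4,7a-dimethyloctahydro-1H-indene-4-carboxylic acid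
Conditions: MeMgBr (3.2 equiv), CuI (5 mol %), (R)-Tol-BINAP (7.5 mol %), t-BuOMe, −20 °C; aq HCl
Reagents that add atoms: methylmagnesium bromide, C[Mg]Br
Why: Copper-catalysed asymmetric conjugate addition of MeMgBr to an E-enoate, in which the Tol-BINAP–copper complex picks the enoate face far from the core so that C-13 is set as R under catalyst control, the first equivalent of MeMgBr only deprotonating the acid.

**Step 9**
Reactants: 16 (1Z,3aR,4S,7aR)-1-[(4R)-6-methoxy-4-methyl-6-oxohexylidene]-4,7a-dimethyloctahydro-1H-indene-4-carboxylic acid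
Product: 18 (1S,4aR,5S,8aR)-5-[(3R)-5-methoxy-3-methyl-5-oxopentyl]-1,4a-dimethyl-6-oxodecahydronaphthalene-1-carboxylic acid, via iodonio lactone 17 (not isolated)
Conditions: PhI(OH)OTs (1.1 equiv), (CF3)2CHOH–H2O (19:1), 0 °C
Reagents that add atoms: hydroxy(tosyloxy)iodobenzene, Cc1ccc(cc1)S(=O)(=O)OI(O)c1ccccc1
Why: Proposed new method: a carboxyl-assisted oxidative ring expansion of an unactivated trisubstituted alkylidenecyclopentane by trivalent iodine, in which PhI(OH)OTs adds to C-9 from the convex face while the 1,3-diaxial C-4 carboxyl captures C-8 from the concave face (17), the hindered secondary C–I bond then leaves as PhI with an antiperiplanar 1,2-shift of the electron-rich quaternary C-10 (retention at C-10, inversion at C-9) rather than of the C-7 methylene, and water opens the acyloxycarbenium ion to the C-8 ketone and the free acid, so that Z geometry plus convex attack put H-9 on the concave face and the side chain syn to C-20, which I also estimate to be the equatorial and more stable epimer; the closest known reactions are the Koser-reagent ring expansion of aryl-conjugated exocyclic alkenes (aryl migration), the tosyloxylactonisation of alkenoic acids and the semipinacol D-homoannulation of steroidal 17-hydroxy-20-sulfonates.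

**Step 10**
Reactants: 18 (1S,4aR,5S,8aR)-5-[(3R)-5-methoxy-3-methyl-5-oxopentyl]-1,4a-dimethyl-6-oxodecahydronaphthalene-1-carboxylic acid
Product: 19 (1S,4aS,5R,8aR)-5-[(3R)-5-methoxy-3-methyl-5-oxopentyl]-1,4a-dimethyl-6-methylidenedecahydronaphthalene-1-carboxylic acid (target)
Conditions: Ph3PCH3Br (4.2 equiv), KN(SiMe3)2 (4.0 equiv), THF, 0 → 45 °C; aq HCl to pH 3
Reagents that add atoms: methyltriphenylphosphonium bromide, C[P+](c1ccccc1)(c1ccccc1)c1ccccc1.[Br-]
Why: Wittig methylenation as is routine for 8-oxolabdanes, with the phosphonium salt in slight excess over base so that the methyl ester survives, the acid carried as its carboxylate, and C-9 not expected to drift because it already holds what I estimate to be the more stable equatorial configuration.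

**Compound list**
1 | 5-chloropentanenitrile | N#CCCCCCl | starting material
2 | 2-methylcyclopent-2-en-1-one | CC1=CCCC1=O | starting material
3 | lithium enolate of 5-chloro-2-(2-methyl-3-oxocyclopentyl)pentanenitrile (racemic; the enantiomer carried on is drawn) | [Li+].[O-]C1=C(C)[C@H](C(CCCCl)C#N)CC1 | intermediate
4 | (±)-cis-7a-methyl-1-oxooctahydro-1H-indene-4-carbonitrile, (3aS,7aR) drawn, C-4 epimers | O=C1CC[C@@H]2[C@@]1(C)CCCC2C#N | intermediate
5 | dilithio dianion of 4 (ketone enolate plus N-lithio ketenimine; racemic) | [Li+].[Li+].[O-]C1=CC[C@@H]2[C@@]1(C)CCCC2=C=[N-] | intermediate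
6 | (±)-4,7a-dimethyl-1-oxooctahydro-1H-indene-4-carbonitrile, (3aS,4S,7aR) drawn | O=C1CC[C@@H]2[C@@]1(C)CCC[C@]2(C)C#N | intermediate
7 | (±)-4,7a-dimethyl-1-oxooctahydro-1H-indene-4-carboxylic acid, (3aR,4S,7aR) drawn | O=C1CC[C@@H]2[C@@]1(C)CCC[C@]2(C)C(=O)O | intermediate
8 | 1-phenylethylammonium (3aR,4S,7aR)-4,7a-dimethyl-1-oxooctahydro-1H-indene-4-carboxylate (one amine enantiomer, its configuration not encoded in the SMILES) | O=C1CC[C@@H]2[C@@]1(C)CCC[C@]2(C)C(=O)[O-].CC([NH3+])c1ccccc1 | intermediate
9 | (3aR,4S,7aR)-4,7a-dimethyl-1-oxooctahydro-1H-indene-4-carboxylic acid, single enantiomer | O=C1CC[C@@H]2[C@@]1(C)CCC[C@]2(C)C(=O)O | intermediate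
10 | 5-bromopent-1-ene | C=CCCCBr | starting material
11 | (pent-4-en-1-yl)triphenylphosphonium bromide | C=CCCC[P+](c1ccccc1)(c1ccccc1)c1ccccc1.[Br-] | intermediate
12 | (pent-4-en-1-ylidene)triphenylphosphorane | C=CCCC=P(c1ccccc1)(c1ccccc1)c1ccccc1 | intermediate
13 | (1Z,3aR,4S,7aR)-4,7a-dimethyl-1-(pent-4-en-1-ylidene)octahydro-1H-indene-4-carboxylic acid | C[C@@]12CCC[C@](C)(C(=O)O)[C@@H]1CC/C2=C/CCC=C | intermediate
14 | methyl acrylate | C=CC(=O)OC | starting material
15 | (1Z,3aR,4S,7aR)-1-[(4E)-6-methoxy-6-oxohex-4-en-1-ylidene]-4,7a-dimethyloctahydro-1H-indene-4-carboxylic acid | C[C@@]12CCC[C@](C)(C(=O)O)[C@@H]1CC/C2=C/CC/C=C/C(=O)OC | intermediate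
16 | (1Z,3aR,4S,7aR)-1-[(4R)-6-methoxy-4-methyl-6-oxohexylidene]-4,7a-dimethyloctahydro-1H-indene-4-carboxylic acid | C[C@@]12CCC[C@](C)(C(=O)O)[C@@H]1CC/C2=C/CC[C@@H](C)CC(=O)OC | intermediate
17 | C19–O–C8 δ-lactone bearing a phenyliodonio group at C-9, tosylate salt | C[C@@]12CCC[C@@]3(C)[C@@H]1CC[C@@]2(OC3=O)[C@H](CC[C@@H](C)CC(=O)OC)[I+]c1ccccc1.Cc1ccc(cc1)S(=O)(=O)[O-] | intermediate
18 | (1S,4aR,5S,8aR)-5-[(3R)-5-methoxy-3-methyl-5-oxopentyl]-1,4a-dimethyl-6-oxodecahydronaphthalene-1-carboxylic acid | O=C1CC[C@@H]2[C@@](C)(CCC[C@]2(C)C(=O)O)[C@@H]1CC[C@@H](C)CC(=O)OC | intermediate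
19 | (1S,4aS,5R,8aR)-5-[(3R)-5-methoxy-3-methyl-5-oxopentyl]-1,4a-dimethyl-6-methylidenedecahydronaphthalene-1-carboxylic acid | C=C1CC[C@@H]2[C@@](C)(CCC[C@]2(C)C(=O)O)[C@@H]1CC[C@@H](C)CC(=O)OC | target

**Step count:** 10 steps in total. The longest linear sequence is 9 steps (steps 1–4 and 6–10).

**The three steps most likely to fail**

Step 9 (the new ring expansion). The iodonio lactone could be intercepted by tosylate or water, or C-7 could migrate instead of C-10. The fallback uses known chemistry, sets out from 16 and returns at 18. OsO4 (cat.)/N-methylmorpholine N-oxide dihydroxylates C8=C9 from the convex face to give the 8,9-diol F1. MsCl/pyridine sulfonylates only the secondary C-9 hydroxyl to give the hydroxy mesylate F2. KOt-Bu in THF then triggers the classical semipinacol ring enlargement, with C-10 anti to the mesylate and inversion at C-9, giving 18 with the same C-9 configuration.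

Step 1 (annulation). The lithiated nitrile may add 1,2 or simply enolise the enone. The fallback sets out from 2 and returns at 4, and it replaces the hard carbanion by a soft one. Methyl cyanoacetate is alkylated with 1-bromo-3-chloropropane (K2CO3, DMF) to methyl 5-chloro-2-cyanopentanoate F3. DBU-catalysed Michael addition of this donor to 2 gives the open cyano ester adduct F4. KOt-Bu/NaI closes ring A to the bicyclic cyano ester F5, and Krapcho demethoxycarbonylation (LiCl, wet DMSO, 150 °C) delivers 4.

Step 2 (dianion methylation). Methylation at C-7 or incomplete C-4 deprotonation could spoil chemoselectivity. The fallback sets out from 4 and returns at 6, and it removes the competing enolate altogether. Ethylene glycol/TsOH converts 4 into the dioxolane nitrile F6. LiN(i-Pr)2 then MeI gives the C-4 methylated dioxolane F7, where the bulkier axial ketal carbon shields the concave face even better. Aqueous HCl in THF then releases 6.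

**Further compounds**
F1 | step 9 | (8,9-diol) (3aR,4S,7aR)-1-hydroxy-1-[(4R)-1-hydroxy-6-methoxy-4-methyl-6-oxohexyl]-4,7a-dimethyloctahydro-1H-indene-4-carboxylic acid, both hydroxyls delivered from the convex face | C[C@@]12CCC[C@](C)(C(=O)O)[C@@H]1CC[C@]2(O)[C@@H](O)CC[C@@H](C)CC(=O)OC
F2 | step 9 | C-9 methanesulfonate of F1 | C[C@@]12CCC[C@](C)(C(=O)O)[C@@H]1CC[C@]2(O)[C@@H](OS(C)(=O)=O)CC[C@@H](C)CC(=O)OC
F3 | step 1 | methyl 5-chloro-2-cyanopentanoate | COC(=O)C(CCCCl)C#N
F4 | step 1 | methyl 5-chloro-2-cyano-2-(2-methyl-3-oxocyclopentyl)pentanoate (racemic) | O=C1CC[C@@H](C(CCCCl)(C#N)C(=O)OC)C1C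
F5 | step 1 | methyl (±)-cis-4-cyano-7a-methyl-1-oxooctahydro-1H-indene-4-carboxylate | O=C1CC[C@@H]2[C@@]1(C)CCCC2(C#N)C(=O)OC
F6 | step 2 | ethylene ketal of 4 (racemic) | O1CCOC12CC[C@@H]3[C@@]2(C)CCCC3C#N
F7 | step 2 | ethylene ketal of 6 (racemic) | O1CCOC12CC[C@@H]3[C@@]2(C)CCC[C@]3(C)C#N
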